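**Retrosynthetic overview**

1. Side-chain numbering: C1 = CH(OH) on the lactone, C4 = C(CH3)OH, C5=C6, C7 = CH2, C8(CH3)=C9, C10–C11, then furan C3. The last disconnection is C6–C7 (vinyl CH to allyl CH2), giving E-alkenylstannane 17 (C1–C6 plus lactone) and a 2-methylallyl cation equivalent (C7–C11 plus furan).
2. Enabling feature: the triad C7–C8(CH3)=C9 next to that bond is a 2-methylallyl unit. It is stored as the three ring carbons of cyclopropyl mesylate 23 (C8 = C–OMs, C7 = ring CH2, C9 = ring CH carrying the furylethyl arm cis to methyl). Strain-driven disrotatory opening gives the E-allyl electrophile, which is coupled at C7 in the same flask.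
3. 23 comes from Kulinkovich cyclopropanation of ethyl acetate with 3-(but-3-enyl)furan, made from 3-bromofuran (furan ring bought).
4. 17 comes from alkyne 16. The γ-lactone arises by 5-exo opening (inversion at the quaternary carbon) of the Shi epoxide of Johnson–Claisen ester 12. The C4 carbinol comes from the Sharpless epoxide of geraniol via epoxy chloride to alkyne.
5. Ring order: oxirane (step 1, opened in step 3), oxirane (step 8), γ-lactone (step 9); cyclopropane (step 13), opened in step 15.

Key step: step 15

Remark: cyclopropanes 22 and 23 are racemic (only the cis relative configuration matters, since both ring stereocentres are destroyed in step 15). The carbinol centre of 9 and 11 is an inconsequential epimer mixture. Geraniol, 3-bromofuran, ethyl acetate, triethyl orthoacetate and the two Grignard solutions are taken as commercial.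

**Route**

Step 1
Reactants: 1 geraniol
Product: 2 [(2S,3S)-3-methyl-3-(4-methylpent-3-en-1-yl)oxiran-2-yl]methanol
Conditions: Ti(OiPr)4 (5 mol %), L-(+)-diethyl tartrate (6 mol %), t-BuOOH, 4 Å MS, CH2Cl2, −20 °C
Reagents that add atoms: tert-butyl hydroperoxide, CC(C)(C)OO
Why: Sharpless asymmetric epoxidation, in which the allylic hydroxyl binds the Ti–tartrate complex so that only the 2,3-alkene reacts and the L-(+)-tartrate ligand should deliver oxygen to the face giving the (2S,3S)-epoxide, fixing the tertiary C–O stereocentre (C4 of the target chain).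

Step 2
Reactants: 2 [(2S,3S)-3-methyl-3-(4-methylpent-3-en-1-yl)oxiran-2-yl]methanol
Product: 3 (2S,3R)-3-(chloromethyl)-2-methyl-2-(4-methylpent-3-en-1-yl)oxirane
Conditions: PPh3, CCl4, NaHCO3, reflux
Reagents that add atoms: carbon tetrachloride, ClC(Cl)(Cl)Cl
Why: Appel chlorination (SN2 at the primary carbinol via the alkoxyphosphonium salt) under buffered conditions should leave the epoxide and both stereocentres untouched (the descriptor change at the CH carbon is only a CIP priority effect).

Step 3
Reactants: 3 (2S,3R)-3-(chloromethyl)-2-methyl-2-(4-methylpent-3-en-1-yl)oxirane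
Product: 4 (3S)-3,7-dimethyloct-6-en-1-yn-3-ol
Conditions: n-BuLi (3.2 equiv), THF, −78 to −30 °C; aq. NH4Cl
Reagents that add atoms: none
Why: Base-induced fragmentation of a 2,3-epoxy chloride to a propargylic alcohol, in which deprotonation at CH2Cl with anti-elimination opens the epoxide, a second elimination of LiCl gives the alkyne, and the tertiary C–O bond is never broken so its configuration is retained.

Step 4
Reactants: 4 (3S)-3,7-dimethyloct-6-en-1-yn-3-ol
Product: 5 [(3S)-3,7-dimethyloct-6-en-1-yn-3-yl]oxy(triethyl)silane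
Conditions: TESOTf, 2,6-lutidine, CH2Cl2, −78 to 0 °C
Reagents that add atoms: triethylsilyl trifluoromethanesulfonate, CC[Si](CC)(CC)OS(=O)(=O)C(F)(F)F
Why: Silyl triflate with a hindered base silylates even a tertiary propargylic alcohol, and the TES ether masks the carbinol against the later Claisen and epoxide-opening chemistry.

Step 5
Reactants: 5 [(3S)-3,7-dimethyloct-6-en-1-yn-3-yl]oxy(triethyl)silane
Product: 7 (4S)-4-methyl-4-[(triethylsilyl)oxy]hex-5-ynal, via ozonide 6 (not isolated)
Conditions: O3, CH2Cl2, −78 °C (Sudan III end point); then PPh3, −78 °C to rt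
Reagents that add atoms: ozone, [O-][O+]=O
Why: Ozonolysis with reductive work-up, relying on the much faster addition of ozone to the electron-rich trisubstituted alkene than to the terminal alkyne, with phosphine reduction of the ozonide giving the aldehyde.

Step 6
Reactants: 7 (4S)-4-methyl-4-[(triethylsilyl)oxy]hex-5-ynal; 8 isopropenylmagnesium bromide
Product: 9 (3RS,6S)-2,6-dimethyl-6-[(triethylsilyl)oxy]oct-1-en-7-yn-3-ol
Conditions: THF, −78 °C; aq. NH4Cl
Reagents that add atoms: none
Why: Grignard 1,2-addition to the aldehyde at low temperature should outpace deprotonation of the alkyne, and the new carbinol centre need not be controlled because it becomes sp2 in step 7.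

Step 7
Reactants: 9 (3RS,6S)-2,6-dimethyl-6-[(triethylsilyl)oxy]oct-1-en-7-yn-3-ol; 10 triethyl orthoacetate
Product: 12 ethyl (4E,8S)-4,8-dimethyl-8-[(triethylsilyl)oxy]dec-4-en-9-ynoate, via ketene acetal 11 (not isolated)
Conditions: MeC(OEt)3 (excess), EtCO2H (5 mol %), 135–140 °C, EtOH distilled off
Reagents that add atoms: none
Why: Johnson–Claisen rearrangement, in which orthoester exchange and loss of ethanol give the ketene acetal whose chair-like [3,3] shift places the carbinol substituent equatorial and so should deliver the E-trisubstituted γ,δ-unsaturated ester with the two-carbon ester arm in place.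

Step 8
Reactants: 12 ethyl (4E,8S)-4,8-dimethyl-8-[(triethylsilyl)oxy]dec-4-en-9-ynoate
Product: 13 ethyl 3-{(2R,3R)-2-methyl-3-[(3S)-3-methyl-3-(triethylsilyloxy)pent-4-yn-1-yl]oxiran-2-yl}propanoate
Conditions: D-fructose-derived Shi ketone (0.3 equiv), Oxone, K2CO3, Bu4NHSO4, MeCN/DMM/aq. borate–EDTA buffer (pH 10.5), 0 °C
Reagents that add atoms: potassium peroxymonosulfate (Oxone), [K+].[O-]S(=O)(=O)OO
Why: Shi epoxidation, in which the chiral dioxirane from the D-fructose-derived ketone attacks E-trisubstituted alkenes through a spiro transition state and should give the (R,R)-epoxide, while alkyne, ester and silyl ether are inert to the dioxirane.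

Step 9
Reactants: 13 ethyl 3-{(2R,3R)-2-methyl-3-[(3S)-3-methyl-3-(triethylsilyloxy)pent-4-yn-1-yl]oxiran-2-yl}propanoate
Product: 15 (5S)-5-[(1R,4S)-1-hydroxy-4-methyl-4-(triethylsilyloxy)hex-5-yn-1-yl]-5-methyloxolan-2-one, via epoxy acid 14 (not isolated)
Conditions: LiOH·H2O, THF/H2O, 0 °C to rt; then 1 M HCl to pH 3, extraction; then CSA (10 mol %), CH2Cl2, 0 °C
Reagents that add atoms: lithium hydroxide, [Li+].[OH-]
Why: Saponification followed by acid-catalysed 5-exo-tet epoxide opening by the carboxylic acid at the tertiary carbon (Markovnikov, with inversion) forms the γ-lactone and sets the (S)-quaternary centre, the retained epoxide C–O bond at the secondary carbon becomes the (R)-hydroxyl, and the silyl ether keeps the tertiary carbinol from competing as nucleophile.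

Step 10
Reactants: 15 (5S)-5-[(1R,4S)-1-hydroxy-4-methyl-4-(triethylsilyloxy)hex-5-yn-1-yl]-5-methyloxolan-2-one
Product: 16 (5S)-5-[(1R,4S)-1,4-dihydroxy-4-methylhex-5-yn-1-yl]-5-methyloxolan-2-one
Conditions: HF·pyridine, pyridine/THF, 0 °C to rt
Reagents that add atoms: none
Why: Fluoride-mediated cleavage of the silyl ether (driven by the Si–F bond) under buffered conditions should leave lactone, alkyne and both carbinols intact.

Step 11
Reactants: 16 (5S)-5-[(1R,4S)-1,4-dihydroxy-4-methylhex-5-yn-1-yl]-5-methyloxolan-2-one
Product: 17 (5S)-5-[(1R,4S,5E)-1,4-dihydroxy-4-methyl-6-(tributylstannyl)hex-5-en-1-yl]-5-methyloxolan-2-one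
Conditions: Bu3SnH (1.2 equiv), PdCl2(PPh3)2 (2 mol %), THF, 0 °C to rt
Reagents that add atoms: tributyltin hydride, CCCC[SnH](CCCC)CCCC
Why: Pd-catalysed hydrostannation, a syn addition of H–SnBu3 across the terminal alkyne that places tin on the terminal carbon, away from the fully substituted propargylic centre, and should give the E-alkenylstannane.

Step 12
Reactants: 18 3-bromofuran; 19 but-3-en-1-ylmagnesium bromide
Product: 20 3-(but-3-en-1-yl)furan
Conditions: NiCl2(dppp) (2 mol %), Et2O/THF, 0 °C to reflux
Reagents that add atoms: none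
Why: Kumada cross-coupling, in which Ni(0)/dppp inserts into the furan C3–Br bond and the bidentate ligand favours reductive elimination over β-hydride elimination of the primary alkyl group.

Step 13
Reactants: 20 3-(but-3-en-1-yl)furan; 21 ethyl acetate
Product: 22 rac-(1S,2S)-2-[2-(furan-3-yl)ethyl]-1-methylcyclopropan-1-ol (methyl and side chain cis)
Conditions: c-C6H11MgCl (4.5 equiv, slow addition), ClTi(OiPr)3 (1.0 equiv), THF, rt
Reagents that add atoms: none
Why: Kulinkovich cyclopropanation in its alkene-exchange form, in which the titanacyclopropane from the cyclohexyl Grignard exchanges cyclohexene for terminal alkene 20 and adds twice to the ester carbonyl, ring closure placing the side chain trans to the O–Ti group so that methyl and side chain end up cis (both new centres racemic).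

Step 14
Reactants: 22 rac-(1S,2S)-2-[2-(furan-3-yl)ethyl]-1-methylcyclopropan-1-ol
Product: 23 rac-(1S,2S)-2-[2-(furan-3-yl)ethyl]-1-methylcyclopropyl methanesulfonate
Conditions: MsCl, Et3N, CH2Cl2, 0 °C
Reagents that add atoms: methanesulfonyl chloride, CS(=O)(=O)Cl
Why: Sulfonylation of the tertiary cyclopropanol through sulfene, giving a cyclopropyl sulfonate that resists spontaneous ionisation and can be handled until a Lewis acid is added.

Step 15
Reactants: 23 rac-(1S,2S)-2-[2-(furan-3-yl)ethyl]-1-methylcyclopropyl methanesulfonate; 17 (5S)-5-[(1R,4S,5E)-1,4-dihydroxy-4-methyl-6-(tributylstannyl)hex-5-en-1-yl]-5-methyloxolan-2-one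
Product: 25 (5S)-5-[(1R,4S,5E,8E)-11-(furan-3-yl)-1,4-dihydroxy-4,8-dimethylundeca-5,8-dien-1-yl]-5-methyloxolan-2-one, via allyl bromide 24 (not isolated)
Conditions: 23 (1.3 equiv), MgBr2·OEt2 (2 equiv), Et2O, reflux; then 17, Pd2(dba)3 (2.5 mol %), AsPh3 (10 mol %), NMP, rt to 40 °C
Reagents that add atoms: none
Why: Mg(II) coordinates the mesylate of 23 and ionisation is concerted with disrotatory 2π-electrocyclic cleavage of the distal C7–C9 ring bond (release of cyclopropane strain), the furylethyl group trans to the leaving group rotating outward so that the 2-methylallyl cation collapses with bromide at its unsubstituted terminus to the (E)-allyl bromide 24; Pd(0) then adds oxidatively to 24, the alkenyl group of 17 is transmetalated from tin with retention, and reductive elimination at the less hindered CH2 terminus forges the allyl CH2–vinyl CH bond. The closest known reaction types are the magnesium-halide-induced cyclopropyl-to-allyl opening of tertiary cyclopropyl sulfonates and the Stille coupling of allyl halides with alkenylstannanes used for skipped dienes. No ring is closed and no new stereocentre is formed; the only ring event is the opening of the temporary cyclopropane. The E geometry at C8=C9 is dictated by the cis relationship of methyl and side chain in 23 (torquoselectivity under the Woodward–Hoffmann rules), and the E geometry at C5=C6 by the stannane. The step needs linear rather than branched allyl coupling and no migration of the 1,4-diene into conjugation; the unsubstituted allyl terminus and the neutral, base-free conditions should secure both, and the free hydroxyls, the lactone and the furan are inert to them.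

**Compound list**

1 | geraniol, (2E)-3,7-dimethylocta-2,6-dien-1-ol | OC/C=C(\C)CCC=C(C)C | starting material
2 | [(2S,3S)-3-methyl-3-(4-methylpent-3-en-1-yl)oxiran-2-yl]methanol | OC[C@@H]1O[C@@]1(C)CCC=C(C)C | intermediate
3 | (2S,3R)-3-(chloromethyl)-2-methyl-2-(4-methylpent-3-en-1-yl)oxirane | ClC[C@@H]1O[C@@]1(C)CCC=C(C)C | intermediate
4 | (3S)-3,7-dimethyloct-6-en-1-yn-3-ol | C#C[C@@](C)(O)CCC=C(C)C | intermediate
5 | [(3S)-3,7-dimethyloct-6-en-1-yn-3-yl]oxy(triethyl)silane | C#C[C@@](C)(O[Si](CC)(CC)CC)CCC=C(C)C | intermediate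
6 | 3,3-dimethyl-5-[(3S)-3-methyl-3-(triethylsilyloxy)pent-4-yn-1-yl]-1,2,4-trioxolane (ozonide, epimers at C5) | C#C[C@@](C)(O[Si](CC)(CC)CC)CCC1OOC(C)(C)O1 | intermediate
7 | (4S)-4-methyl-4-[(triethylsilyl)oxy]hex-5-ynal | C#C[C@@](C)(O[Si](CC)(CC)CC)CCC=O | intermediate
8 | isopropenylmagnesium bromide | C=C(C)[Mg]Br | starting material
9 | (3RS,6S)-2,6-dimethyl-6-[(triethylsilyl)oxy]oct-1-en-7-yn-3-ol | C#C[C@@](C)(O[Si](CC)(CC)CC)CCC(O)C(C)=C | intermediate
10 | triethyl orthoacetate | CC(OCC)(OCC)OCC | starting material
11 | 1-ethoxyvinyl ether of 9 (mixed ketene acetal) | C#C[C@@](C)(O[Si](CC)(CC)CC)CCC(OC(=C)OCC)C(C)=C | intermediate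
12 | ethyl (4E,8S)-4,8-dimethyl-8-[(triethylsilyl)oxy]dec-4-en-9-ynoate | C#C[C@@](C)(O[Si](CC)(CC)CC)CC/C=C(\C)CCC(=O)OCC | intermediate
13 | ethyl 3-{(2R,3R)-2-methyl-3-[(3S)-3-methyl-3-(triethylsilyloxy)pent-4-yn-1-yl]oxiran-2-yl}propanoate | C#C[C@@](C)(O[Si](CC)(CC)CC)CC[C@H]1O[C@]1(C)CCC(=O)OCC | intermediate
14 | 3-{(2R,3R)-2-methyl-3-[(3S)-3-methyl-3-(triethylsilyloxy)pent-4-yn-1-yl]oxiran-2-yl}propanoic acid | C#C[C@@](C)(O[Si](CC)(CC)CC)CC[C@H]1O[C@]1(C)CCC(=O)O | intermediate
15 | (5S)-5-[(1R,4S)-1-hydroxy-4-methyl-4-(triethylsilyloxy)hex-5-yn-1-yl]-5-methyloxolan-2-one | C#C[C@@](C)(O[Si](CC)(CC)CC)CC[C@@H](O)[C@]1(C)CCC(=O)O1 | intermediate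
16 | (5S)-5-[(1R,4S)-1,4-dihydroxy-4-methylhex-5-yn-1-yl]-5-methyloxolan-2-one | C#C[C@@](C)(O)CC[C@@H](O)[C@]1(C)CCC(=O)O1 | intermediate
17 | (5S)-5-[(1R,4S,5E)-1,4-dihydroxy-4-methyl-6-(tributylstannyl)hex-5-en-1-yl]-5-methyloxolan-2-one | CCCC[Sn](CCCC)(CCCC)/C=C/[C@@](C)(O)CC[C@@H](O)[C@]1(C)CCC(=O)O1 | intermediate
18 | 3-bromofuran | Brc1ccoc1 | starting material
19 | but-3-en-1-ylmagnesium bromide | C=CCC[Mg]Br | starting material
20 | 3-(but-3-en-1-yl)furan | C=CCCc1ccoc1 | intermediate
21 | ethyl acetate | CCOC(C)=O | starting material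
22 | rac-(1S,2S)-2-[2-(furan-3-yl)ethyl]-1-methylcyclopropan-1-ol (one enantiomer drawn) | C[C@]1(O)C[C@@H]1CCc1ccoc1 | intermediate
23 | rac-(1S,2S)-2-[2-(furan-3-yl)ethyl]-1-methylcyclopropyl methanesulfonate (one enantiomer drawn) | C[C@]1(OS(C)(=O)=O)C[C@@H]1CCc1ccoc1 | intermediate
24 | 3-[(3E)-5-bromo-4-methylpent-3-en-1-yl]furan | C/C(=C\CCc1ccoc1)CBr | intermediate
25 | (5S)-5-[(1R,4S,5E,8E)-11-(furan-3-yl)-1,4-dihydroxy-4,8-dimethylundeca-5,8-dien-1-yl]-5-methyloxolan-2-one (CNP0151262.1) | C/C(=C\CCc1ccoc1)C/C=C/[C@@](C)(O)CC[C@@H](O)[C@]1(C)CCC(=O)O1 | target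

**Step count and risks**

Total step count: 15. Longest linear sequence: 12 steps (steps 1–11, then 15); the allyl branch (steps 12–14) is three steps.

Steps most likely to fail:

Step 15. The allyl cation may be trapped unselectively (some secondary bromide, whose oxidative addition would give an anti π-allyl and erode the E geometry). The 2-methyl-substituted π-allyl palladium may undergo syn/anti isomerisation before transmetalation. Magnesium salts may ionise or protodestannylate the tertiary allylic alcohol partner. The fallback replaces the π-allyl/tin coupling by an sp–sp3 coupling followed by trans-reduction. It sets out from alkyne 16 and from bromide 24 (isolated after the MgBr2 stage, or taken from the fallback to step 13) and comes back at 25. Copper(I)-mediated SN2 alkynylation of 24 with 16 (CuI, NaI, K2CO3, DMF, rt) should give the skipped enyne, the 5-yne analogue of the target F1. Hydroxyl-directed ruthenium-catalysed trans-hydrostannation ([Cp*RuCl]4 cat., Bu3SnH, CH2Cl2) should place tin on the carbon next to the carbinol and give the (5Z)-5-stannyl diene F2. Protodestannylation with retention (copper(I) thiophene-2-carboxylate, Bu4N diphenylphosphinate, DMF) should then give 25 with the E-C5=C6 alkene and the lactone untouched.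

Step 13. Exchange of cyclohexene for the alkene on titanium may be inefficient, the ester may be consumed by the cyclohexyl-derived titanium species, and cis selectivity may be incomplete, which would carry through as E/Z erosion in step 15. The fallback abandons the cyclopropane and builds the E-trisubstituted alkene by metathesis. It sets out from 20 and comes back at 24. Cross-metathesis of 20 with methacrolein (Hoveyda–Grubbs II, CH2Cl2, 40 °C) should give (2E)-5-(furan-3-yl)-2-methylpent-2-enal F3 under thermodynamic E control. Luche reduction (NaBH4, CeCl3·7H2O, MeOH, 0 °C) should give (2E)-5-(furan-3-yl)-2-methylpent-2-en-1-ol F4. Appel bromination (CBr4, PPh3, CH2Cl2, 0 °C) gives 24, which enters step 15 directly at the palladium stage.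

Step 7. Under hot acidic conditions the tertiary silyl ether may be lost, after which the freed propargylic carbinol can enter a competing propargyl Claisen (allenoate formation); E selectivity may also be incomplete. The fallback installs the ester arm by allylic oxidation and alkylation in place of cleavage and rearrangement. It sets out from 5 and from 21, bypasses steps 5–7 and comes back at 12. Selenium dioxide oxidation (cat. SeO2, t-BuOOH, CH2Cl2, rt), which is selective for the E-methyl group, should give (2E,6S)-2,6-dimethyl-6-[(triethylsilyl)oxy]oct-2-en-7-yn-1-ol F5. Appel bromination (CBr4, PPh3, CH2Cl2, 0 °C) gives the allylic bromide [(3S,6E)-8-bromo-3,7-dimethyloct-6-en-1-yn-3-yl]oxy(triethyl)silane F6. SN2 alkylation with the lithium enolate of 21 (LiHMDS, THF/DMPU, −78 °C, 2.2 equiv so that the alkyne C–H is covered) then gives 12.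

**Further compounds**

F1 | step 15 | (5S)-5-[(1R,4S,8E)-11-(furan-3-yl)-1,4-dihydroxy-4,8-dimethylundec-8-en-5-yn-1-yl]-5-methyloxolan-2-one | C/C(=C\CCc1ccoc1)CC#C[C@@](C)(O)CC[C@@H](O)[C@]1(C)CCC(=O)O1
F2 | step 15 | (5S)-5-[(1R,4S,5Z,8E)-11-(furan-3-yl)-1,4-dihydroxy-4,8-dimethyl-5-(tributylstannyl)undeca-5,8-dien-1-yl]-5-methyloxolan-2-one | C/C(=C\CCc1ccoc1)C/C=C(\[Sn](CCCC)(CCCC)CCCC)[C@@](C)(O)CC[C@@H](O)[C@]1(C)CCC(=O)O1
F3 | step 13 | (2E)-5-(furan-3-yl)-2-methylpent-2-enal | C/C(=C\CCc1ccoc1)C=O
F4 | step 13 | (2E)-5-(furan-3-yl)-2-methylpent-2-en-1-ol | C/C(=C\CCc1ccoc1)CO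
F5 | step 7 | (2E,6S)-2,6-dimethyl-6-[(triethylsilyl)oxy]oct-2-en-7-yn-1-ol | C#C[C@@](C)(O[Si](CC)(CC)CC)CC/C=C(\C)CO
F6 | step 7 | [(3S,6E)-8-bromo-3,7-dimethyloct-6-en-1-yn-3-yl]oxy(triethyl)silane | C#C[C@@](C)(O[Si](CC)(CC)CC)CC/C=C(\C)CBr
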